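**Retrosynthetic overview**
1. Target ⇒ trans-2-ethynyl alcohol 20; the α-methylene lactone is closed last by Pd cyclocarbonylation.
2. 20 ⇒ decalin alkene 17 by an oxidative ring expansion: oxygen is inserted into the ring-fusion C–C bond (Criegee-type 1,2-shift of carbon to oxygen, then hydride capture), which makes both oxepanes and the ether bridge at once.
3. 17 ⇒ dienone 11; reduction, acylation with the acid, face-selective epoxidation and acetylide opening set the three contiguous ring-B centres.
4. 11 ⇒ cis-ketol 8 by radical cyclization (ring A, secondary methyl) of cyclohexenone 7 ⇒ CBS desymmetrisation of dione 5 (quaternary carbon) ⇐ cyclohexane-1,3-dione + pent-4-enal + MeI.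
5. Ring order: carbocycle B (bought) → carbocycle A (step 5) → two oxepanes by ring expansion (step 12) → lactone (step 13).

Assumption: the ester is (2R)-2-methylbutanoate exactly as drawn, and (R)-2-methylbutanoic acid is bought as the single enantiomer.

Step 1
Reactants: 1 cyclohexane-1,3-dione; 2 pent-4-enal
Product: 3 2-(pent-4-en-1-yl)cyclohexane-1,3-dione
Conditions: Hantzsch ester (1.0 equiv), L-proline (10 mol%), CH2Cl2, rt
Reagents that add atoms: none
Why: Organocatalytic three-component reductive alkylation (Knoevenagel condensation then Hantzsch-ester transfer hydrogenation) gives clean C-monoalkylation of the 1,3-dione without O-alkylation, and no stereocentre is formed.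

Step 2
Reactants: 3 2-(pent-4-en-1-yl)cyclohexane-1,3-dione; 4 iodomethane
Product: 5 2-methyl-2-(pent-4-en-1-yl)cyclohexane-1,3-dione
Conditions: MeI, K2CO3, acetone, 56 °C
Reagents that add atoms: none
Why: Enolate C-alkylation of the 2-alkyl-1,3-dione with the small soft electrophile MeI builds the quaternary carbon of the later ring fusion, and the product is still achiral.

Step 3
Reactants: 5 2-methyl-2-(pent-4-en-1-yl)cyclohexane-1,3-dione
Product: 6 (2R,3R)-3-hydroxy-2-methyl-2-(pent-4-en-1-yl)cyclohexan-1-one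
Conditions: (S)-Me-CBS (20 mol%), catecholborane (1.1 equiv), toluene, −78 to −40 °C; then MeOH, aq. work-up
Reagents that add atoms: none
Why: Corey–Bakshi–Shibata reduction desymmetrises the prochiral dione (catalyst picks one enantiotopic carbonyl, hydride enters syn to the small methyl), which fixes the quaternary centre as R; the carbinol centre is only a relay and is erased in steps 4 and 6.

Step 4
Reactants: 6 (2R,3R)-3-hydroxy-2-methyl-2-(pent-4-en-1-yl)cyclohexan-1-one
Product: 7 (2R)-2-methyl-2-(pent-4-en-1-yl)cyclohex-3-en-1-one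
Conditions: Burgess reagent (1.5 equiv), toluene, 60 °C
Reagents that add atoms: none
Why: Burgess syn-elimination can only take a β-hydrogen from the ring CH2 because the other neighbour is quaternary, so the relay carbinol carbon becomes sp2 (no axial oxygen beside the quaternary centre in the next step) while the ketone and the R quaternary centre stay untouched.

Step 5
Reactants: 7 (2R)-2-methyl-2-(pent-4-en-1-yl)cyclohex-3-en-1-one
Product: 8 (4aS,5S,8aR)-5,8a-dimethyl-3,4,4a,5,6,7,8,8a-octahydronaphthalen-4a-ol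
Conditions: Fe(acac)3 (30 mol%), PhSiH3 (2.5 equiv), EtOH/ethylene glycol 5:1, 60 °C
Reagents that add atoms: none
Why: Iron-hydride hydrogen-atom transfer to the terminal alkene gives the secondary radical, which adds 6-exo to the ketone before the alkoxy radical is reduced (HAT-initiated radical cyclization onto a ketone); axial attack anti to the pseudoaxial angular methyl through a chair with the new methyl equatorial should give the cis-fused ketol with the hydroxyl and both methyls on one face, so the secondary methyl is cis to the angular methyl as in the target.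

Step 6
Reactants: 8 (4aS,5S,8aR)-5,8a-dimethyl-3,4,4a,5,6,7,8,8a-octahydronaphthalen-4a-ol
Product: 10 (4aS,5S,8aS)-4a-hydroxy-5,8a-dimethyl-4a,5,6,7,8,8a-hexahydronaphthalen-1(4H)-one, via allylic hydroperoxide 9 (not isolated)
Conditions: O2, TPP (cat.), white LED, CH2Cl2, 0 °C; then Ac2O, pyridine, DMAP (cat.), 0 °C to rt
Reagents that add atoms: dioxygen O=O
Why: Schenck ene reaction of singlet oxygen at the only ene-active alkene (hydrogen can come only from the allylic CH2, the other allylic carbon is quaternary) puts oxygen on the carbon next to the quaternary centre with shift of the double bond, and Kornblum–DeLaMare dehydration of the hydroperoxide gives the enone, so the hydroperoxide stereocentre is lost.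

Step 7
Reactants: 10 (4aS,5S,8aS)-4a-hydroxy-5,8a-dimethyl-4a,5,6,7,8,8a-hexahydronaphthalen-1(4H)-one
Product: 11 (5S,8aS)-5,8a-dimethyl-6,7,8,8a-tetrahydronaphthalen-1(5H)-one
Conditions: Burgess reagent (2 equiv), toluene, 70 °C
Reagents that add atoms: none
Why: Burgess syn-elimination of the tertiary alcohol uses the syn hydrogen of the acidic γ-CH2 (the hydrogen on the methyl-bearing carbon is anti to the hydroxyl and cannot be used), giving the linear dienone without touching the two remaining stereocentres.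

Step 8
Reactants: 11 (5S,8aS)-5,8a-dimethyl-6,7,8,8a-tetrahydronaphthalen-1(5H)-one
Product: 12 (1S,5S,8aS)-5,8a-dimethyl-1,5,6,7,8,8a-hexahydronaphthalen-1-ol
Conditions: NaBH4, CeCl3·7H2O, MeOH, −78 °C
Reagents that add atoms: none
Why: Luche 1,2-reduction, in which hydride adds anti to the axial angular methyl on the neighbouring carbon (as in Wieland–Miescher-type ketones) and gives the alcohol cis to that methyl.

Step 9
Reactants: 12 (1S,5S,8aS)-5,8a-dimethyl-1,5,6,7,8,8a-hexahydronaphthalen-1-ol; 13 (2R)-2-methylbutanoic acid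
Product: 14 (1S,5S,8aS)-5,8a-dimethyl-1,5,6,7,8,8a-hexahydronaphthalen-1-yl (2R)-2-methylbutanoate
Conditions: DCC (1.2 equiv), DMAP (10 mol%), CH2Cl2, 0 °C to rt
Reagents that add atoms: none
Why: Steglich esterification acylates the hindered allylic alcohol with retention at the carbinol carbon and at the α-stereocentre of the acid.

Step 10
Reactants: 14 (1S,5S,8aS)-5,8a-dimethyl-1,5,6,7,8,8a-hexahydronaphthalen-1-yl (2R)-2-methylbutanoate
Product: 15 (1R,2R,3R,5S,8aS)-2,3-epoxy-5,8a-dimethyl-1,2,3,5,6,7,8,8a-octahydronaphthalen-1-yl (2R)-2-methylbutanoate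
Conditions: (R,R)-Jacobsen Mn(salen)Cl (5 mol%), 4-phenylpyridine N-oxide (20 mol%), aq. NaOCl (pH 11.3), CH2Cl2, 0 °C
Reagents that add atoms: sodium hypochlorite [Na+].[O-]Cl
Why: Jacobsen–Katsuki epoxidation reacts at the cis-disubstituted alkene of the conjugated diene rather than the hindered trisubstituted one, and oxygen is delivered on the face opposite to the angular methyl and the ester (substrate bias, expected to be matched with the (R,R) catalyst), giving the epoxide trans to the ester.

Step 11
Reactants: 15 (1R,2R,3R,5S,8aS)-2,3-epoxy-5,8a-dimethyl-1,2,3,5,6,7,8,8a-octahydronaphthalen-1-yl (2R)-2-methylbutanoate; 16 acetylene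
Product: 17 (1R,2R,3R,5S,8aS)-3-ethynyl-2-hydroxy-5,8a-dimethyl-1,2,3,5,6,7,8,8a-octahydronaphthalen-1-yl (2R)-2-methylbutanoate
Conditions: acetylene, n-BuLi, THF, −78 °C; BF3·OEt2 (1.2 equiv), then 15, −78 °C; aq. NH4Cl
Reagents that add atoms: none
Why: Yamaguchi-type BF3-promoted opening of the vinyl epoxide by lithium acetylide is an SN2 attack at the allylic carbon with inversion, so the ethynyl group ends trans to the new hydroxyl and on the face of the ester and the angular methyl (the trans relationship needed for the lactone).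

Step 12
Reactants: 17 (1R,2R,3R,5S,8aS)-3-ethynyl-2-hydroxy-5,8a-dimethyl-1,2,3,5,6,7,8,8a-octahydronaphthalen-1-yl (2R)-2-methylbutanoate
Product: 20 (1R,2S,3R,4R,6R,7S)-4-ethynyl-3-hydroxy-1,7-dimethyl-11-oxabicyclo[4.4.1]undecan-2-yl (2R)-2-methylbutanoate, via triethylsilyl peroxide 18 (not isolated), via bridged oxocarbenium ion 19 (not isolated)
Conditions: Co(thd)2 (5 mol%), O2 (1 atm), Et3SiH (3 equiv), ClCH2CH2Cl, rt; then Ar purge, BF3·OEt2 (0.3 equiv), −78 to −30 °C
Reagents that add atoms: dioxygen O=O
Why: Proposed new method: a one-flask reductive Criegee ring expansion in which Mukaiyama–Isayama hydrosilylperoxidation puts Et3SiOO on the ring-fusion carbon (H to the alkene CH), catalytic BF3 then ionises the O–O bond with antiperiplanar 1,2-shift of the tertiary, methyl-bearing ring-fusion carbon from carbon to oxygen (retention, tertiary migrates before secondary or primary) to give bridged oxocarbenium ion 19, and the Et3SiH already present reduces 19 on its only open face so that both oxepanes and the cis ether bridge form together, the closest known reactions being the Criegee rearrangement of 9-decalyl peresters to 1-acyloxy-11-oxabicyclo[4.4.1]undecanes, Lewis-acid Hock fragmentation of silyl peroxides with allylsilane capture, and Et3SiH ionic hydrogenation of oxocarbenium ions.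

Step 13
Reactants: 20 (1R,2S,3R,4R,6R,7S)-4-ethynyl-3-hydroxy-1,7-dimethyl-11-oxabicyclo[4.4.1]undecan-2-yl (2R)-2-methylbutanoate; 21 carbon monoxide
Product: 22 CNP0136059.1
Conditions: PdCl2 (5 mol%), SnCl2 (5 mol%), PPh3 (10 mol%), CO (7 atm), MeCN, 75 °C
Reagents that add atoms: none
Why: Pd-catalysed cyclocarbonylation of the homopropargylic alcohol (CO inserted between the hydroxyl oxygen and the internal alkyne carbon) closes the trans-fused α-methylene-γ-butyrolactone without touching any stereocentre and gives the target.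

**Compound list**
1 | cyclohexane-1,3-dione | O=C1CCCC(=O)C1 | starting material
2 | pent-4-enal | C=CCCC=O | starting material
3 | 2-(pent-4-en-1-yl)cyclohexane-1,3-dione | C=CCCCC1C(=O)CCCC1=O | intermediate
4 | iodomethane | CI | starting material
5 | 2-methyl-2-(pent-4-en-1-yl)cyclohexane-1,3-dione | C=CCCCC1(C)C(=O)CCCC1=O | intermediate
6 | (2R,3R)-3-hydroxy-2-methyl-2-(pent-4-en-1-yl)cyclohexan-1-one | C=CCCC[C@]1(C)[C@H](O)CCCC1=O | intermediate
7 | (2R)-2-methyl-2-(pent-4-en-1-yl)cyclohex-3-en-1-one | C=CCCC[C@]1(C)C=CCCC1=O | intermediate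
8 | (4aS,5S,8aR)-5,8a-dimethyl-3,4,4a,5,6,7,8,8a-octahydronaphthalen-4a-ol (cis-fused; OH and both methyls on one face) | C[C@]12CCC[C@H](C)[C@@]1(O)CCC=C2 | intermediate
9 | (1R,4aS,5S,8aR)-1-hydroperoxy-5,8a-dimethyl-1,4,4a,5,6,7,8,8a-octahydronaphthalen-4a-ol (allylic hydroperoxide; C1 epimers converge) | C[C@]12CCC[C@H](C)[C@@]1(O)CC=C[C@H]2OO | intermediate (not isolated)
10 | (4aS,5S,8aS)-4a-hydroxy-5,8a-dimethyl-4a,5,6,7,8,8a-hexahydronaphthalen-1(4H)-one | C[C@]12CCC[C@H](C)[C@@]1(O)CC=CC2=O | intermediate
11 | (5S,8aS)-5,8a-dimethyl-6,7,8,8a-tetrahydronaphthalen-1(5H)-one | C[C@]12CCC[C@H](C)C1=CC=CC2=O | intermediate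
12 | (1S,5S,8aS)-5,8a-dimethyl-1,5,6,7,8,8a-hexahydronaphthalen-1-ol | C[C@]12CCC[C@H](C)C1=CC=C[C@@H]2O | intermediate
13 | (2R)-2-methylbutanoic acid | CC[C@@H](C)C(=O)O | starting material
14 | (1S,5S,8aS)-5,8a-dimethyl-1,5,6,7,8,8a-hexahydronaphthalen-1-yl (2R)-2-methylbutanoate | C[C@]12CCC[C@H](C)C1=CC=C[C@@H]2OC(=O)[C@H](C)CC | intermediate
15 | (1R,2R,3R,5S,8aS)-2,3-epoxy-5,8a-dimethyl-1,2,3,5,6,7,8,8a-octahydronaphthalen-1-yl (2R)-2-methylbutanoate (epoxide opposite to the 8a-methyl and the ester) | C[C@]12CCC[C@H](C)C1=C[C@H]3O[C@H]3[C@@H]2OC(=O)[C@H](C)CC | intermediate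
16 | acetylene | C#C | starting material
17 | (1R,2R,3R,5S,8aS)-3-ethynyl-2-hydroxy-5,8a-dimethyl-1,2,3,5,6,7,8,8a-octahydronaphthalen-1-yl (2R)-2-methylbutanoate | C[C@]12CCC[C@H](C)C1=C[C@H](C#C)[C@@H](O)[C@@H]2OC(=O)[C@H](C)CC | intermediate
18 | (1R,2R,3R,4aR,5S,8aR)-3-ethynyl-2-hydroxy-5,8a-dimethyl-4a-(triethylsilylperoxy)decahydronaphthalen-1-yl (2R)-2-methylbutanoate (C4a epimers converge) | C[C@]12CCC[C@H](C)[C@]1(OO[Si](CC)(CC)CC)C[C@H](C#C)[C@@H](O)[C@@H]2OC(=O)[C@H](C)CC | intermediate (not isolated)
19 | bridged oxocarbenium ion of the 11-oxabicyclo[4.4.1]undecane (C6=O11+), as its triethylsilanolate–BF3 ion pair | O[C@@H]1[C@@H](C#C)CC2=[O+][C@](C)(CCC[C@@H]2C)[C@H]1OC(=O)[C@H](C)CC.CC[Si](CC)(CC)O[B-](F)(F)F | intermediate (not isolated)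
20 | (1R,2S,3R,4R,6R,7S)-4-ethynyl-3-hydroxy-1,7-dimethyl-11-oxabicyclo[4.4.1]undecan-2-yl (2R)-2-methylbutanoate | O[C@@H]1[C@@H](C#C)C[C@H]2O[C@](C)(CCC[C@@H]2C)[C@H]1OC(=O)[C@H](C)CC | intermediate
21 | carbon monoxide | [C-]#[O+] | starting material
22 | CNP0136059.1 (the 11-oxabicyclo[4.4.1]undecane of 20 with an α-methylene-γ-butyrolactone trans-fused across C3–C4 and the (2R)-2-methylbutanoate on C2) | C=C1C(=O)O[C@@H]2[C@@H]1C[C@H]1O[C@](C)(CCC[C@@H]1C)[C@H]2OC(=O)[C@H](C)CC | target

**Totals**
Total step count: 13. Longest linear sequence: 13 steps (from cyclohexane-1,3-dione; all other inputs are small reagent-like starting materials).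

**Three steps most likely to fail**

Step 5 (radical cyclization). The risks are hydrogen-atom transfer to, or radical addition onto, the ring alkene, and a wrong configuration at the new methyl centre; this configuration cannot be corrected later. Fallback, from 6 back to 10: leave out step 4 and cyclise hydroxy ketone 6 itself with Fe(acac)3/PhSiH3, so that no second alkene is present, to give (1R,4aS,5S,8aR)-5,8a-dimethyldecahydronaphthalene-1,4a-diol F1. IBX in DMSO at 75 °C then oxidises the secondary alcohol to (4aS,5S,8aS)-4a-hydroxy-5,8a-dimethyloctahydronaphthalen-1(2H)-one F2 and dehydrogenates it in the same flask to 10, which also replaces step 6. The price is an axial hydroxyl next to the reacting carbonyl, which may lower the selectivity at the methyl centre, so this is the second choice.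

Step 10 (epoxidation). The risks are attack at the trisubstituted alkene and the wrong face. Fallback, from 11 back to 15: Weitz–Scheffer epoxidation of dienone 11 (H2O2, NaOH, MeOH, 0 °C) touches only the enone double bond, anti to the angular methyl, and gives (2R,3R,5S,8aS)-2,3-epoxy-5,8a-dimethyl-2,3,6,7,8,8a-hexahydronaphthalen-1(5H)-one F3. Reduction with DIBAL-H at −78 °C (or NaBH4/CeCl3) gives (1R,2S,3R,5S,8aS)-2,3-epoxy-5,8a-dimethyl-1,2,3,5,6,7,8,8a-octahydronaphthalen-1-ol F4, and DCC/DMAP esterification with 13 gives 15.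

Step 12 (proposed reductive Criegee ring expansion). The risks are migration of the secondary carbon instead of the tertiary one, loss of a proton from the oxocarbenium ion (enol ether, epimerisation of the neighbouring methyl centre), and interference of cobalt residues or the free hydroxyl. Fallback with known chemistry, from 17 back to 20: run only the Mukaiyama–Isayama silylperoxidation and isolate silyl peroxide 18. HF·pyridine in THF frees (1R,2R,3R,4aR,5S,8aR)-3-ethynyl-4a-hydroperoxy-2-hydroxy-5,8a-dimethyldecahydronaphthalen-1-yl (2R)-2-methylbutanoate F5. Acid-catalysed Hock–Criegee rearrangement (cat. TsOH, wet CH2Cl2, 0 °C) gives the bridged hemiketal (1R,2S,3R,4R,6R,7S)-4-ethynyl-3,6-dihydroxy-1,7-dimethyl-11-oxabicyclo[4.4.1]undecan-2-yl (2R)-2-methylbutanoate F6. Ionic hydrogenation of the hemiketal with Et3SiH/BF3·OEt2 at −78 °C gives 20.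

Further compounds
F1 | step 5 | (1R,4aS,5S,8aR)-5,8a-dimethyldecahydronaphthalene-1,4a-diol | C[C@]12CCC[C@H](C)[C@@]1(O)CCC[C@H]2O
F2 | step 5 | (4aS,5S,8aS)-4a-hydroxy-5,8a-dimethyloctahydronaphthalen-1(2H)-one | C[C@]12CCC[C@H](C)[C@@]1(O)CCCC2=O
F3 | step 10 | (2R,3R,5S,8aS)-2,3-epoxy-5,8a-dimethyl-2,3,6,7,8,8a-hexahydronaphthalen-1(5H)-one | C[C@]12CCC[C@H](C)C1=C[C@H]3O[C@H]3C2=O
F4 | step 10 | (1R,2S,3R,5S,8aS)-2,3-epoxy-5,8a-dimethyl-1,2,3,5,6,7,8,8a-octahydronaphthalen-1-ol | C[C@]12CCC[C@H](C)C1=C[C@H]3O[C@H]3[C@@H]2O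
F5 | step 12 | (1R,2R,3R,4aR,5S,8aR)-3-ethynyl-4a-hydroperoxy-2-hydroxy-5,8a-dimethyldecahydronaphthalen-1-yl (2R)-2-methylbutanoate | C[C@]12CCC[C@H](C)[C@]1(OO)C[C@H](C#C)[C@@H](O)[C@@H]2OC(=O)[C@H](C)CC
F6 | step 12 | (1R,2S,3R,4R,6R,7S)-4-ethynyl-3,6-dihydroxy-1,7-dimethyl-11-oxabicyclo[4.4.1]undecan-2-yl (2R)-2-methylbutanoate | O[C@@H]1[C@@H](C#C)C[C@@]2(O)O[C@](C)(CCC[C@@H]2C)[C@H]1OC(=O)[C@H](C)CC
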